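**Retrosynthetic overview**
1. Final stage: phenol unmasking, hydroxyl-directed α-epoxidation of the C3=C4 alkene and acylation of the C8 hydroxyl, all on a trans-fused guai-3-ene-8β,10α-diol.
2. That alkene comes from a 10α-hydroxy-guai-4-en-3-one by reductive 1,3-transposition of its tosylhydrazone (allylic diazene), which puts H on C5 (β) and creates the trans ring fusion.
3. Key step: photochemical santonin-type rearrangement of a cross-conjugated eudesma-1,4-dien-3-one in aqueous acid. The six/six skeleton becomes five/seven, and C1 (α-H) and C10 (α-OH, β-CH3) are set in one stereospecific event.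
4. The eudesmadienone is (R)-carvone (ring B, C7) plus ethyl vinyl ketone (ring A), joined by an auxiliary-controlled deconjugative Michael addition and aldol condensation. The surviving C8=C9 alkene gives the 8β-OH by trans-diaxial bromohydrin formation.
5. Ring order: ring B from the chiral pool, ring A by annulation, then both reorganised photochemically into the five- and seven-membered rings; the epoxide ring is formed last.

Assumption: intermediates are described with eudesmane/guaiane numbering (C4–CH3, C7–isopropyl, C8–O, C10–CH3; β = face of the C10 methyl group; 7αH means isopropyl β), and O-benzylisovanillic acid is taken as a commercial reagent.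

**Route**

Step 1
Reactants: 1 (R)-(−)-carvone
Product: 2 (R)-carvotanacetone [(5R)-2-methyl-5-(propan-2-yl)cyclohex-2-en-1-one]
Conditions: H2 (1 atm), RhCl(PPh3)3 (3 mol %), benzene, 25 °C
Reagents that add atoms: none
Why: Chemoselective homogeneous hydrogenation saturates the unhindered 1,1-disubstituted isopropenyl alkene far faster than the trisubstituted conjugated enone alkene, so the chiral-pool stereocentre (future C7, isopropyl β) is carried through unchanged.

Step 2
Reactants: 2 (R)-carvotanacetone; 3 (R)-(+)-1-phenylethylamine; 4 ethyl vinyl ketone (pent-1-en-3-one)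
Product: 7 (2R,5R)-2-methyl-2-(3-oxopentyl)-5-(propan-2-yl)cyclohex-3-en-1-one, via N-(1-phenylethyl) ketimine 5 (not isolated), via Michael-adduct ketimine 6 (not isolated)
Conditions: 3 (1.05 equiv), TsOH (1 mol %), toluene, reflux (Dean–Stark); then 4 (1.5 equiv), THF, 40 °C, 72 h; then 20% aq. AcOH, 25 °C
Reagents that add atoms: water, O
Why: Proposed new method: the secondary dienamine tautomer of ketimine 5 (N–C5=C10–C9=C8) adds to the enone only through its α-carbon C10, because the Pfau–d'Angelo aza-ene-like Michael transition state needs syn transfer of the N–H hydrogen through a six-membered array that the remote δ-carbon cannot reach, so the alkene ends deconjugated at C8=C9 and the (R)-1-phenylethyl group screens one enamine face to set the quaternary C10 with its methyl cis to the isopropyl group; the closest known reactions are the chiral-imine (d'Angelo) Michael addition used to make α-cyperone from dihydrocarvone and the α-alkylation of Stork dienamines.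

Step 3
Reactants: 7 (2R,5R)-2-methyl-2-(3-oxopentyl)-5-(propan-2-yl)cyclohex-3-en-1-one
Product: 8 (4aR,7R)-1,4a-dimethyl-7-(propan-2-yl)-4,4a,7,8-tetrahydronaphthalen-2(3H)-one (7αH-eudesma-4,8-dien-3-one)
Conditions: NaOMe (0.3 equiv), MeOH, 25 → 60 °C
Reagents that add atoms: none
Why: Base-mediated intramolecular aldol condensation (second stage of a Robinson annulation) closes ring A as the tetrasubstituted enone, while the C8=C9 alkene cannot move into conjugation because C10 is quaternary; no stereocentre is formed or touched.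

Step 4
Reactants: 8 7αH-eudesma-4,8-dien-3-one
Product: 9 bromohydrin 9α-bromo-8β-hydroxy-7αH-eudesm-4-en-3-one
Conditions: NBS (1.1 equiv), acetone/H2O (4:1), 0 °C, dark
Reagents that add atoms: N-bromosuccinimide, O=C1CCC(=O)N1Br; water, O
Why: Bromohydrin formation in which the bromonium ion forms on the α face, anti to the axial angular methyl group, and water opens it trans-diaxially at C8 (C9 is neopentyl), the same Fürst–Plattner outcome as 5α-bromo-6β-hydroxy formation from steroid 5-enes, which sets the 8β (axial) hydroxyl cis to the equatorial 7β-isopropyl group.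

Step 5
Reactants: 9 bromohydrin 9α-bromo-8β-hydroxy-7αH-eudesm-4-en-3-one
Product: 10 hydroxy enone 8β-hydroxy-7αH-eudesm-4-en-3-one
Conditions: Bu3SnH (1.3 equiv), (PhSe)2 (10 mol %), AIBN (10 mol %), benzene, 80 °C
Reagents that add atoms: none
Why: Radical chain dehalogenation removes the C9 bromine without touching C8, and benzeneselenol generated in situ from (PhSe)2 traps the C9 radical fast enough to suppress 3-exo attack on the enone (vinyl migration).

Step 6
Reactants: 10 hydroxy enone 8β-hydroxy-7αH-eudesm-4-en-3-one
Product: 11 dienone 8β-hydroxy-7αH-eudesma-1,4-dien-3-one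
Conditions: DDQ (1.5 equiv), dioxane, 100 °C
Reagents that add atoms: none
Why: DDQ dehydrogenation of a 4-en-3-one under neutral conditions (hydride abstraction from C1 of the enol) installs the C1=C2 alkene to give the cross-conjugated cyclohexadienone chromophore, and the saturated secondary alcohol is inert to DDQ.

Step 7
Reactants: 11 dienone 8β-hydroxy-7αH-eudesma-1,4-dien-3-one
Product: 12 dihydroxy enone 8β,10α-dihydroxy-1αH-guai-4-en-3-one
Conditions: hν (medium-pressure Hg lamp, Pyrex, λ > 290 nm), AcOH/H2O (45:55), N2, 25 °C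
Reagents that add atoms: water, O
Why: Santonin-type photorearrangement of a 4-methyl cross-conjugated cyclohexadienone in aqueous acid (C1–C5 bonding to a cyclopropyl oxyallyl zwitterion, O-protonation, cleavage of the C5–C10 cyclopropane bond and capture of the C10 cation by water anti to the departing bond) converts the six/six skeleton into the five/seven skeleton stereospecifically, giving 1α-H and 10α-OH/10β-CH3 from the 10β-methyl dienone exactly as santonin gives isophotosantonic lactone.

Step 8
Reactants: 12 dihydroxy enone 8β,10α-dihydroxy-1αH-guai-4-en-3-one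
Product: 13 tosylhydrazone of 12 at C3
Conditions: TsNHNH2 (1.3 equiv), EtOH, 60 °C
Reagents that add atoms: p-toluenesulfonyl hydrazide, Cc1ccc(cc1)S(=O)(=O)NN
Why: Condensation of the conjugated cyclopentenone carbonyl with tosylhydrazide gives the α,β-unsaturated tosylhydrazone needed for reductive transposition, under neutral conditions that leave the tertiary alcohol and all stereocentres untouched.

Step 9
Reactants: 13 tosylhydrazone of 12
Product: 15 trans-fused guai-3-ene-8β,10α-diol (1αH,5βH), via allylic diazene 14 (not isolated)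
Conditions: catecholborane (4 equiv), CHCl3, 0 °C; then NaOAc·3H2O (3 equiv), 60 °C
Reagents that add atoms: none
Why: Kabalka alkene-transposing reduction in which hydride adds to C3 from the α face (anti to the C10 substituent on C1), acetate-induced loss of sulfinate gives the 3β-diazene, and its retro-ene [1,5]-hydrogen shift with loss of N2 places hydrogen on C5 from the same β face and moves the alkene to C3=C4, creating the trans ring fusion as in the conversion of steroid 4-en-3-ones into 5β-3-enes.

Step 10
Reactants: 15 trans-fused guai-3-ene-8β,10α-diol; 16 3-(benzyloxy)-4-methoxybenzoic acid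
Product: 17 (1αH,5βH)-10α-hydroxyguai-3-en-8β-yl 3-(benzyloxy)-4-methoxybenzoate
Conditions: 16 (1.3 equiv), DCC (1.5 equiv), DMAP (0.3 equiv), CH2Cl2, 25 → 40 °C
Reagents that add atoms: none
Why: Steglich esterification acylates the secondary 8β-hydroxyl selectively because the tertiary 10α-hydroxyl is too hindered to react with the acylpyridinium intermediate, and configuration at C8 is retained.

Step 11
Reactants: 17 (1αH,5βH)-10α-hydroxyguai-3-en-8β-yl 3-(benzyloxy)-4-methoxybenzoate
Product: 18 3α,4α-epoxy-10α-hydroxy-1αH,5βH-guaian-8β-yl 3-(benzyloxy)-4-methoxybenzoate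
Conditions: VO(acac)2 (5 mol %), t-BuOOH (1.5 equiv), CH2Cl2, 0 → 25 °C
Reagents that add atoms: tert-butyl hydroperoxide, CC(C)(C)OO
Why: Hydroxyl-directed epoxidation in which the tertiary 10α-hydroxyl binds vanadium and delivers the peroxide oxygen to the α face of the trisubstituted C3=C4 alkene (the β face is further screened by the C10 methyl group), giving the 3α,4α-epoxide, which the syn hydroxyl cannot open.

Step 12
Reactants: 18 3α,4α-epoxy-10α-hydroxy-1αH,5βH-guaian-8β-yl 3-(benzyloxy)-4-methoxybenzoate
Product: 19 (1R,3R,4S,5S,7R,8R,10R)-3α,4α-epoxy-10α-hydroxy-1αH,5βH-guaian-8β-yl 3-hydroxy-4-methoxybenzoate (CNP0264062.2)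
Conditions: H2 (1 atm), 10% Pd/C, EtOAc, 25 °C
Reagents that add atoms: none
Why: Hydrogenolysis of the benzyl aryl ether under neutral conditions frees the phenol without affecting the aryl ester, the tertiary alcohol or the trisubstituted aliphatic epoxide.

**Compound list**

1 | (R)-(−)-carvone [(5R)-2-methyl-5-(prop-1-en-2-yl)cyclohex-2-en-1-one] | CC1=CC[C@H](CC1=O)C(C)=C | starting material
2 | (R)-carvotanacetone [(5R)-2-methyl-5-(propan-2-yl)cyclohex-2-en-1-one] | CC1=CC[C@H](CC1=O)C(C)C | intermediate
3 | (R)-(+)-1-phenylethylamine | C[C@@H](N)c1ccccc1 | starting material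
4 | ethyl vinyl ketone (pent-1-en-3-one) | CCC(=O)C=C | starting material
5 | N-[(R)-1-phenylethyl] ketimine of 2 (1-azadiene, in equilibrium with its secondary dienamine) | CC1=CC[C@H](CC1=N[C@H](C)c2ccccc2)C(C)C | intermediate
6 | N-[(R)-1-phenylethyl] ketimine of 7 (Michael adduct) | CCC(=O)CC[C@]1(C)C=C[C@@H](C(C)C)CC1=N[C@H](C)c2ccccc2 | intermediate
7 | (2R,5R)-2-methyl-2-(3-oxopentyl)-5-(propan-2-yl)cyclohex-3-en-1-one | CCC(=O)CC[C@]1(C)C=C[C@@H](C(C)C)CC1=O | intermediate
8 | (4aR,7R)-1,4a-dimethyl-7-(propan-2-yl)-4,4a,7,8-tetrahydronaphthalen-2(3H)-one (7αH-eudesma-4,8-dien-3-one) | C1=C[C@@]2(C)CCC(=O)C(C)=C2C[C@@H]1C(C)C | intermediate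
9 | 9α-bromo-8β-hydroxy-7αH-eudesm-4-en-3-one | O[C@@H]1[C@@H](Br)[C@@]2(C)CCC(=O)C(C)=C2C[C@@H]1C(C)C | intermediate
10 | 8β-hydroxy-7αH-eudesm-4-en-3-one | O[C@@H]1C[C@@]2(C)CCC(=O)C(C)=C2C[C@@H]1C(C)C | intermediate
11 | 8β-hydroxy-7αH-eudesma-1,4-dien-3-one | O[C@@H]1C[C@@]2(C)C=CC(=O)C(C)=C2C[C@@H]1C(C)C | intermediate
12 | (1R,7R,8R,10R)-8β,10α-dihydroxy-1αH-guai-4-en-3-one | O[C@@H]1C[C@@](C)(O)[C@@H]2CC(=O)C(C)=C2C[C@@H]1C(C)C | intermediate
13 | C3 p-toluenesulfonylhydrazone of 12 | O[C@@H]1C[C@@](C)(O)[C@@H]2CC(=NNS(=O)(=O)c3ccc(C)cc3)C(C)=C2C[C@@H]1C(C)C | intermediate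
14 | 3β-diazenyl-1αH-guai-4-ene-8β,10α-diol (allylic diazene) | O[C@@H]1C[C@@](C)(O)[C@@H]2C[C@H](N=N)C(C)=C2C[C@@H]1C(C)C | intermediate
15 | (1R,5S,7R,8R,10R)-1αH,5βH-guai-3-ene-8β,10α-diol | O[C@@H]1C[C@@](C)(O)[C@@H]2CC=C(C)[C@H]2C[C@@H]1C(C)C | intermediate
16 | 3-(benzyloxy)-4-methoxybenzoic acid (O-benzylisovanillic acid) | COc1ccc(cc1OCc1ccccc1)C(=O)O | starting material
17 | (1αH,5βH)-10α-hydroxyguai-3-en-8β-yl 3-(benzyloxy)-4-methoxybenzoate | COc1ccc(C(=O)O[C@@H]2C[C@@](C)(O)[C@@H]3CC=C(C)[C@H]3C[C@@H]2C(C)C)cc1OCc1ccccc1 | intermediate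
18 | 3α,4α-epoxy-10α-hydroxy-1αH,5βH-guaian-8β-yl 3-(benzyloxy)-4-methoxybenzoate | COc1ccc(C(=O)O[C@@H]2C[C@@](C)(O)[C@@H]3C[C@H]4O[C@@]4(C)[C@H]3C[C@@H]2C(C)C)cc1OCc1ccccc1 | intermediate
19 | (1R,3R,4S,5S,7R,8R,10R)-3α,4α-epoxy-10α-hydroxy-1αH,5βH-guaian-8β-yl 3-hydroxy-4-methoxybenzoate | COc1ccc(C(=O)O[C@@H]2C[C@@](C)(O)[C@@H]3C[C@H]4O[C@@]4(C)[C@H]3C[C@@H]2C(C)C)cc1O | target

**Step count and risks**

Total step count: 12. Longest linear sequence: 12 steps (1 to 19).

The three steps most likely to fail:

Step 2 is the least precedented step: an enone-derived chiral imine may give aza-Michael or [4+2] products instead of α-alkylation, and the matched/mismatched control at C10 is untested. The fallback sets out from 2 and comes back at 7. It replaces the aza-ene Michael addition by an SN2 alkylation of the metal dienolate: 2 is deprotonated with KOt-Bu in t-BuOH/THF at 0 °C and the potassium dienolate is alkylated at its α-carbon with 2-ethyl-2-(2-iodoethyl)-1,3-dioxolane (deconjugative alkylation, substrate control). This gives the ketal ketone (2R,5R)-2-[2-(2-ethyl-1,3-dioxolan-2-yl)ethyl]-2-methyl-5-(propan-2-yl)cyclohex-3-en-1-one F1, which is separated from its C2 epimer by chromatography. Ketal hydrolysis (PPTS, acetone/H2O, 50 °C) then gives 7.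

Step 7 is mechanistically secure but usually modest in yield: lumiketone, phenol and acetate by-products form, and the enone product can photolyse further. The fallback sets out from 11 and comes back at 12. It switches from hydration of the free alcohol to acetolysis of a masked substrate, the mode that gives O-acetylisophotosantonic lactone from santonin. Compound 11 is acetylated (Ac2O, pyridine, DMAP, 25 °C) to 8β-acetoxy-7αH-eudesma-1,4-dien-3-one F2. Irradiation of F2 in anhydrous AcOH (Pyrex, 25 °C) traps the C10 cation as the acetate, giving 8β,10α-diacetoxy-1αH-guai-4-en-3-one F3. Mild methanolysis (K2CO3, MeOH, 0 °C) removes both acetates to give 12.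

Step 11 depends on the tertiary, bishomoallylic 10α-hydroxyl actually directing the oxidant; if delivery is weak, the β-epoxide (which the 10α-hydroxyl would open to a 4,10-oxide) may compete. The fallback sets out from 17 and comes back at 18. It replaces substrate direction by reagent control: Shi asymmetric epoxidation with the fructose-derived ketone enantiomer matched to the α face, KHSO5 (as 2KHSO5·KHSO4·K2SO4), K2CO3 buffer, MeCN/dimethoxymethane/H2O, 0 °C, gives 18 directly; no new compound is made (F0).

Further compounds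
F1 | step 2 | (2R,5R)-2-[2-(2-ethyl-1,3-dioxolan-2-yl)ethyl]-2-methyl-5-(propan-2-yl)cyclohex-3-en-1-one | CCC1(CC[C@]2(C)C=C[C@@H](C(C)C)CC2=O)OCCO1
F2 | step 7 | 8β-acetoxy-7αH-eudesma-1,4-dien-3-one | CC(=O)O[C@@H]1C[C@@]2(C)C=CC(=O)C(C)=C2C[C@@H]1C(C)C
F3 | step 7 | 8β,10α-diacetoxy-1αH-guai-4-en-3-one | CC(=O)O[C@@H]1C[C@@](C)(OC(C)=O)[C@@H]2CC(=O)C(C)=C2C[C@@H]1C(C)C
F0 | step 11 | none | none
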